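**Retrosynthetic overview**

1. The target comes from the ring B C3-formyl depside by one acidic silane reduction (CHO → CH3, MOM ether off); that aldehyde comes from ozonolysis of methyl 4-hydroxy-6-methyl-2-arylbenzofuran-5-carboxylate.
2. Feature used: the ester unit ring A C1–C(=O)–O–ring B C4, with the one-carbon group on the neighbouring ring B C3, is the ring-opened form of a 2-arylbenzofuran (furan O1 = depside oxygen, furan C2 = ester carbonyl carbon, furan C3 = the C3 methyl carbon), so the di-ortho-substituted aryl ester is made by C=C cleavage and never by acylation.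
3. The benzofuran C5 ester is installed by phenol-directed ortho-formylation, NaClO2 oxidation and O-methylation of the acid; C5 is the only open position ortho to the C4 hydroxyl.
4. The 2-arylbenzofuran comes from a one-pot Sonogashira coupling/5-endo-dig cyclization of 2-iodoorcinol (mirror-symmetric, so either hydroxyl closes to the same furan) with the ring A arylacetylene, itself made from 5-propylresorcinol by Vilsmeier formylation, para-O-methylation, MOM protection and Ohira–Bestmann homologation.
5. Ring order: benzene rings A and B come from the starting materials; the furan ring is the only ring formed (step 6) and it is opened again in step 10.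

Key step: step 10

Remark: the target has no stereocenter; the bridged ozonide of the key step and the dioxetane of its fallback are racemic with ring-enforced relative configuration, and one enantiomer is written in their SMILES.

**Route**

Step 1
Reactants: 1 5-propylbenzene-1,3-diol
Product: 3 2,4-dihydroxy-6-propylbenzaldehyde, via iminium chloride 2 (not isolated)
Conditions: POCl3, DMF, MeCN, 0 °C → rt; then H2O, 50 °C
Reagents that add atoms: N,N-dimethylformamide CN(C)C=O; water O
Why: Vilsmeier–Haack formylation, in which the chloroiminium ion should attack the carbon para to one hydroxyl and ortho to the other rather than the more crowded carbon between the two hydroxyls (as with orcinol), and warm water hydrolyses the iminium salt to the aldehyde.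

Step 2
Reactants: 3 2,4-dihydroxy-6-propylbenzaldehyde
Product: 4 2-hydroxy-4-methoxy-6-propylbenzaldehyde
Conditions: MeI (1.05 equiv), K2CO3 (1 equiv), acetone, rt
Reagents that add atoms: iodomethane CI
Why: Williamson ether synthesis, selective because the C2 hydroxyl is hydrogen-bonded to the formyl group and less acidic, so one equivalent of MeI should alkylate only the C4 phenoxide.

Step 3
Reactants: 4 2-hydroxy-4-methoxy-6-propylbenzaldehyde
Product: 5 4-methoxy-2-(methoxymethoxy)-6-propylbenzaldehyde
Conditions: NaH, THF, 0 °C; then MOMCl, 0 °C → rt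
Reagents that add atoms: chloromethyl methyl ether COCCl
Why: Williamson-type O-alkylation of the chelated phenol after irreversible deprotonation, giving a MOM acetal that keeps this hydroxyl from adding to the alkyne later and that falls off under the acid of the last step.

Step 4
Reactants: 5 4-methoxy-2-(methoxymethoxy)-6-propylbenzaldehyde; 6 dimethyl (1-diazo-2-oxopropyl)phosphonate
Product: 7 2-ethynyl-5-methoxy-1-(methoxymethoxy)-3-propylbenzene
Conditions: K2CO3, MeOH, 0 °C → rt
Reagents that add atoms: none
Why: Seyferth–Gilbert homologation in the Ohira–Bestmann variant, in which methanolysis of 6 frees the diazomethylphosphonate anion, a Horner–Wadsworth–Emmons-type olefination, loss of N2 and a 1,2-shift then deliver the terminal alkyne under a mild base that the acetal and ethers tolerate.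

Step 5
Reactants: 8 orcinol (5-methylbenzene-1,3-diol)
Product: 9 2-iodo-5-methylbenzene-1,3-diol
Conditions: I2, NaHCO3, THF/H2O, 0 °C → rt
Reagents that add atoms: iodine II
Why: Electrophilic aromatic iodination under bicarbonate buffering, which with resorcinols should place iodine on the carbon between the two hydroxyls and so give the symmetrical iodide.

Step 6
Reactants: 7 2-ethynyl-5-methoxy-1-(methoxymethoxy)-3-propylbenzene; 9 2-iodo-5-methylbenzene-1,3-diol
Product: 11 2-[4-methoxy-2-(methoxymethoxy)-6-propylphenyl]-6-methyl-1-benzofuran-4-ol, via alkynylresorcinol 10 (not isolated)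
Conditions: PdCl2(PPh3)2 (cat.), CuI (cat.), Et3N, DMF, degassed, rt → 60 °C
Reagents that add atoms: none
Why: Sonogashira coupling followed in the same pot by metal-promoted 5-endo-dig hydroalkoxylation of the o-alkynylphenol, and because the two hydroxyls of 10 are equivalent by symmetry a single benzofuran should form with the C4 hydroxyl and C6 methyl in place.

Step 7
Reactants: 11 2-[4-methoxy-2-(methoxymethoxy)-6-propylphenyl]-6-methyl-1-benzofuran-4-ol
Product: 12 4-hydroxy-2-[4-methoxy-2-(methoxymethoxy)-6-propylphenyl]-6-methyl-1-benzofuran-5-carbaldehyde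
Conditions: MgCl2, Et3N, (CH2O)n, MeCN, reflux; aq. NH4Cl work-up
Reagents that add atoms: formaldehyde (from paraformaldehyde) C=O
Why: Casnati–Skattebøl ortho-formylation, in which the magnesium phenoxide delivers formaldehyde to C5, the only free carbon ortho to the C4 hydroxyl (the other is ring-fusion carbon C3a), and a second formaldehyde acts as hydride acceptor to give the aldehyde.

Step 8
Reactants: 12 4-hydroxy-2-[4-methoxy-2-(methoxymethoxy)-6-propylphenyl]-6-methyl-1-benzofuran-5-carbaldehyde
Product: 13 4-hydroxy-2-[4-methoxy-2-(methoxymethoxy)-6-propylphenyl]-6-methyl-1-benzofuran-5-carboxylic acid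
Conditions: NaClO2, NaH2PO4, 2-methyl-2-butene (large excess), t-BuOH/THF/H2O, 0 °C → rt
Reagents that add atoms: sodium chlorite NaClO2 [Na+].[O-]Cl=O
Why: Pinnick (Lindgren) oxidation, in which buffered chlorous acid oxidises the aldehyde without harming the MOM acetal and the excess alkene removes HOCl before it can chlorinate the electron-rich rings or furan C3.

Step 9
Reactants: 13 4-hydroxy-2-[4-methoxy-2-(methoxymethoxy)-6-propylphenyl]-6-methyl-1-benzofuran-5-carboxylic acid
Product: 14 methyl 4-hydroxy-2-[4-methoxy-2-(methoxymethoxy)-6-propylphenyl]-6-methyl-1-benzofuran-5-carboxylate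
Conditions: MeI, KHCO3, DMF, rt
Reagents that add atoms: iodomethane CI
Why: SN2 O-alkylation of the carboxylate, chemoselective because KHCO3 deprotonates the acid but not the hydrogen-bonded C4 phenol.

Step 10
Reactants: 14 methyl 4-hydroxy-2-[4-methoxy-2-(methoxymethoxy)-6-propylphenyl]-6-methyl-1-benzofuran-5-carboxylate
Product: 16 methyl 3-formyl-2-hydroxy-4-[4-methoxy-2-(methoxymethoxy)-6-propylbenzoyloxy]-6-methylbenzoate, via secondary ozonide 15 (not isolated)
Conditions: O3 (1.0 equiv, titrated solution in CH2Cl2), CH2Cl2, −78 °C; then PPh3, −78 °C → rt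
Reagents that add atoms: ozone [O-][O+]=O
Why: Ozone adds as a 1,3-dipole across furan C2=C3 of 14, the adduct undergoes cycloreversion and the tethered fragments recombine to the secondary ozonide 15 (Criegee mechanism), whose O–O bond PPh3 reduces, leaving former C2 as the ester carbonyl still bonded to O1 and former C3 as the formyl group on ring B C3. The closest known reaction type is the ozonolysis of 2-arylbenzofurans to 2-(aroyloxy)benzaldehydes. No ring is closed (the furan ring is opened) and no stereocenter remains, the two stereocenters of 15 being destroyed on reduction. The step needs chemoselectivity for the furan double bond over the dialkoxy ring A and the phenolic ring B. This should be secured by the enol-ether character and low aromatic stabilisation of the furan π bond, by the twist of the di-ortho-substituted ring A out of conjugation, by the hydrogen-bonded C5 ester that deactivates ring B, and by dosing exactly one equivalent of ozone at −78 °C. Methanol is left out so that the carbonyl oxide cannot be trapped at the acyl carbon, which would break the depside link.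

Step 11
Reactants: 16 methyl 3-formyl-2-hydroxy-4-[4-methoxy-2-(methoxymethoxy)-6-propylbenzoyloxy]-6-methylbenzoate
Product: 18 Peruvinide A (methyl 2-hydroxy-4-(2-hydroxy-4-methoxy-6-propylbenzoyloxy)-3,6-dimethylbenzoate), via free-phenol aldehyde 17 (not isolated)
Conditions: Et3SiH (excess), TFA/CH2Cl2, 0 °C → rt
Reagents that add atoms: none
Why: Ionic hydrogenation, in which TFA cleaves the MOM acetal (its oxocarbenium ion is reduced by the silane) and protonates the ortho-hydroxy aldehyde, whose benzylic cation, stabilised by the C2 hydroxyl, should take up two hydrides from Et3SiH to give the C3 methyl group while the hindered aryl ester and the methyl ester stay inert to the non-nucleophilic acid.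

**Compound list**

1 | 5-propylbenzene-1,3-diol | CCCc1cc(O)cc(O)c1 | starting material
2 | [(2,4-dihydroxy-6-propylphenyl)methylidene]dimethylammonium chloride | CCCc1cc(O)cc(O)c1C=[N+](C)C.[Cl-] | intermediate (not isolated)
3 | 2,4-dihydroxy-6-propylbenzaldehyde | CCCc1cc(O)cc(O)c1C=O | intermediate
4 | 2-hydroxy-4-methoxy-6-propylbenzaldehyde | CCCc1cc(OC)cc(O)c1C=O | intermediate
5 | 4-methoxy-2-(methoxymethoxy)-6-propylbenzaldehyde | CCCc1cc(OC)cc(OCOC)c1C=O | intermediate
6 | dimethyl (1-diazo-2-oxopropyl)phosphonate | COP(=O)(OC)C(=[N+]=[N-])C(C)=O | starting material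
7 | 2-ethynyl-5-methoxy-1-(methoxymethoxy)-3-propylbenzene | CCCc1cc(OC)cc(OCOC)c1C#C | intermediate
8 | orcinol (5-methylbenzene-1,3-diol) | Cc1cc(O)cc(O)c1 | starting material
9 | 2-iodo-5-methylbenzene-1,3-diol | Cc1cc(O)c(I)c(O)c1 | intermediate
10 | 2-{[4-methoxy-2-(methoxymethoxy)-6-propylphenyl]ethynyl}-5-methylbenzene-1,3-diol | CCCc1cc(OC)cc(OCOC)c1C#Cc1c(O)cc(C)cc1O | intermediate (not isolated)
11 | 2-[4-methoxy-2-(methoxymethoxy)-6-propylphenyl]-6-methyl-1-benzofuran-4-ol | CCCc1cc(OC)cc(OCOC)c1-c1cc2c(O)cc(C)cc2o1 | intermediate
12 | 4-hydroxy-2-[4-methoxy-2-(methoxymethoxy)-6-propylphenyl]-6-methyl-1-benzofuran-5-carbaldehyde | CCCc1cc(OC)cc(OCOC)c1-c1cc2c(O)c(C=O)c(C)cc2o1 | intermediate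
13 | 4-hydroxy-2-[4-methoxy-2-(methoxymethoxy)-6-propylphenyl]-6-methyl-1-benzofuran-5-carboxylic acid | CCCc1cc(OC)cc(OCOC)c1-c1cc2c(O)c(C(=O)O)c(C)cc2o1 | intermediate
14 | methyl 4-hydroxy-2-[4-methoxy-2-(methoxymethoxy)-6-propylphenyl]-6-methyl-1-benzofuran-5-carboxylate | CCCc1cc(OC)cc(OCOC)c1-c1cc2c(O)c(C(=O)OC)c(C)cc2o1 | intermediate
15 | secondary ozonide of 14 (1,2,4-trioxolane spanning former furan C2 and C3; 3,4-benzo-fused 2,6,7,8-tetraoxabicyclo[3.2.1]oct-3-ene with the ring A aryl group at C1; racemic, one enantiomer drawn) | CCCc1cc(OC)cc(OCOC)c1[C@]12OO[C@H](O1)c1c(O2)cc(C)c(C(=O)OC)c1O | intermediate (not isolated)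
16 | methyl 3-formyl-2-hydroxy-4-[4-methoxy-2-(methoxymethoxy)-6-propylbenzoyloxy]-6-methylbenzoate | CCCc1cc(OC)cc(OCOC)c1C(=O)Oc1cc(C)c(C(=O)OC)c(O)c1C=O | intermediate
17 | methyl 3-formyl-2-hydroxy-4-(2-hydroxy-4-methoxy-6-propylbenzoyloxy)-6-methylbenzoate | CCCc1cc(OC)cc(O)c1C(=O)Oc1cc(C)c(C(=O)OC)c(O)c1C=O | intermediate (not isolated)
18 | Peruvinide A (methyl 2-hydroxy-4-(2-hydroxy-4-methoxy-6-propylbenzoyloxy)-3,6-dimethylbenzoate) | CCCc1cc(OC)cc(O)c1C(=O)Oc1cc(C)c(C(=O)OC)c(O)c1C | target

**Step count**

Total: 11 steps. Longest linear sequence: 10 steps (steps 1–4 and 6–11, from 1).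

**Steps most likely to fail**

Step 10. Ozone may keep reacting with the dialkoxy ring A or the phenolic ring B once addition to the furan bond slows (over-oxidation), or the hindered ozonide may be reduced incompletely. The fallback sets out from 14 and uses sensitised photooxygenation (O2, tetraphenylporphyrin, visible light, CH2Cl2, −78 °C). Singlet oxygen should add in a [2+2] sense to the enol-ether bond and give methyl 7-hydroxy-2a-[4-methoxy-2-(methoxymethoxy)-6-propylphenyl]-5-methyl-2a,7b-dihydro-1,2-dioxeto[3,4-b][1]benzofuran-6-carboxylate F1. Warming this dioxetane to room temperature should cleave its O–O and C–C bonds to the same ester aldehyde, so the route is rejoined at 16.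

Step 11. The benzylic cation may be captured by the neighbouring aroyloxy carbonyl oxygen (acyl shift from the phenolic to the benzylic oxygen) or by a second arene (Friedel–Crafts dimerisation) before hydride arrives. The fallback sets out from 16. Hydrogenolysis of the formyl group on zerovalent palladium (H2, Pd/C, EtOAc/AcOH, rt) should give methyl 2-hydroxy-4-[4-methoxy-2-(methoxymethoxy)-6-propylbenzoyloxy]-3,6-dimethylbenzoate F2. Separate hydrolysis of the MOM acetal (aq. HCl, THF, 40 °C) then returns to the route at 18.

Step 6. Oxidative addition to the electron-rich, doubly ortho-hydroxylated iodide may be slow, letting oxidative alkyne homocoupling compete, or the sequence may stall before ring closure. The fallback sets out from 9, which is acetylated (Ac2O, pyridine) to 2-iodo-5-methyl-1,3-phenylene diacetate F3. Sonogashira coupling of this with 7 (PdCl2(PPh3)2, CuI, Et3N, THF, 50 °C) should give 2-{[4-methoxy-2-(methoxymethoxy)-6-propylphenyl]ethynyl}-5-methyl-1,3-phenylene diacetate F4. Cs2CO3 in MeOH/DMF at 60 °C then removes both acetates to give 10, whose phenoxide closes 5-endo-dig onto the alkyne, rejoining the route at 11.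

**Further compounds**

F1 | step 10 | methyl 7-hydroxy-2a-[4-methoxy-2-(methoxymethoxy)-6-propylphenyl]-5-methyl-2a,7b-dihydro-1,2-dioxeto[3,4-b][1]benzofuran-6-carboxylate (cis-fused, racemic) | CCCc1cc(OC)cc(OCOC)c1[C@@]12OO[C@@H]1c1c(O2)cc(C)c(C(=O)OC)c1O
F2 | step 11 | methyl 2-hydroxy-4-[4-methoxy-2-(methoxymethoxy)-6-propylbenzoyloxy]-3,6-dimethylbenzoate | CCCc1cc(OC)cc(OCOC)c1C(=O)Oc1cc(C)c(C(=O)OC)c(O)c1C
F3 | step 6 | 2-iodo-5-methyl-1,3-phenylene diacetate | Cc1cc(OC(C)=O)c(I)c(OC(C)=O)c1
F4 | step 6 | 2-{[4-methoxy-2-(methoxymethoxy)-6-propylphenyl]ethynyl}-5-methyl-1,3-phenylene diacetate | CCCc1cc(OC)cc(OCOC)c1C#Cc1c(OC(C)=O)cc(C)cc1OC(C)=O
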